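The cycloheptane ring (C1, C10, C9, C8, C7, C6, C5; locants defined below) is cut at C7–C8 and C1–C10, so that a cyclopentenone carrying a C7–C6–C5–C1 siloxydiene meets a three-carbon C8–C9–C10 vinylcarbenoid. In one operation a chiral dirhodium catalyst cyclopropanates the silyl enol ether and the cis-divinylcyclopropane rearranges, closing the cycloheptadiene and fixing the quaternary fusion carbon C1 as one enantiomer. The step exploits the C6 oxygen and the C8=C9 alkene (the masked 8,9-diol) flanking C7 in a ring that ends at the methyl-bearing C1. The precursor, 2-[1-(silyloxy)vinyl]-3-methylcyclopent-2-enone, is made regiospecifically by Stille coupling; all later stereocentres are relayed from C1.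

Key step: step 5

Locants (used for every intermediate): C1 methyl-bearing fusion carbon, C2, C3, C4 isopropyl carbinol, C5 fusion CH, C6 ester carbinol, C7, C8 methyl carbinol, C9, C10. β is the face of the bicycle that carries the C1 methyl group, α the other face.

Assumption: Rh2(S-DOSP)4 is taken to give the C1 configuration drawn in 10, by analogy with its known facial sense in cyclopropanations of terminal alkenes with donor/acceptor diazo esters; if the sense is the reverse, Rh2(R-DOSP)4 is used and nothing else changes.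

Step 1
Reactants: 1 tributyl(1-ethoxyethenyl)stannane
Product: 2 acetyltributylstannane
Conditions: HCl (0.1 M aq, cat.), acetone, 0 °C, degassed, argon
Reagents that add atoms: water, O
Why: Enol ether hydrolysis (protonation at the terminal CH2, hydration, loss of ethanol) is a known entry to acylstannanes from 1-alkoxyvinylstannanes, and it moves the later silylation to a ketone whose only α-hydrogens are on the methyl group.

Step 2
Reactants: 2 acetyltributylstannane
Product: 4 tributyl{1-[(tert-butyldimethylsilyl)oxy]ethenyl}stannane, via lithium 1-(tributylstannyl)ethenolate 3 (not isolated)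
Conditions: LiN(i-Pr)2, THF, −78 °C; then t-BuMe2SiCl, DMPU, −78 → 0 °C
Reagents that add atoms: tert-butyldimethylsilyl chloride, CC(C)(C)[Si](C)(C)Cl
Why: Silyl enol ether formation from a kinetic lithium enolate; the acylstannane can enolise in one direction only, so the 1-(silyloxy)vinylstannane forms without any regiochemical choice.

Step 3
Reactants: 4 tributyl{1-[(tert-butyldimethylsilyl)oxy]ethenyl}stannane, 5 2-bromo-3-methylcyclopent-2-en-1-one
Product: 6 2-{1-[(tert-butyldimethylsilyl)oxy]ethenyl}-3-methylcyclopent-2-en-1-one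
Conditions: Pd(PPh3)4 (5 mol%), CuI (10 mol%), DMF, 60 °C; fluoride-free work-up
Reagents that add atoms: none
Why: Stille coupling of an α-bromo enone with an α-oxygenated vinylstannane (CuI-accelerated) joins C5 to C6 with the silyl enol ether already in place, so the γ-hydrogens of a 2-acetyl-3-methylenone, which are activated by both carbonyl groups, never have to be discriminated in an enolisation.

Step 4
Reactants: 7 methyl but-3-enoate
Product: 8 methyl 2-diazobut-3-enoate
Conditions: 4-acetamidobenzenesulfonyl azide, DBU, MeCN, 0 °C; kept cold as a pentane solution and used at once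
Reagents that add atoms: 4-acetamidobenzenesulfonyl azide, CC(=O)Nc1ccc(cc1)S(=O)(=O)N=[N+]=[N-]
Why: Regitz diazo transfer to the DBU-generated dienolate of the β,γ-unsaturated ester gives the vinyldiazoacetate; the methyl ester is chosen because small ester groups are known to give the highest enantioselectivity with dirhodium arylsulfonylprolinate catalysts, and the ester is reduced away later in any case.

Step 5
Reactants: 6 2-{1-[(tert-butyldimethylsilyl)oxy]ethenyl}-3-methylcyclopent-2-en-1-one, 8 methyl 2-diazobut-3-enoate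
Product: 10 methyl (8aR)-4-[(tert-butyldimethylsilyl)oxy]-8a-methyl-3-oxo-1,2,3,5,8,8a-hexahydroazulene-6-carboxylate, via cis-divinylcyclopropane 9 (not isolated)
Conditions: Rh2(S-DOSP)4 [dirhodium tetrakis((S)-N-(4-dodecylphenylsulfonyl)prolinate), divalent rhodium] (1 mol%), hexanes, −78 → 23 °C, 8 (2.5 equiv) added slowly; then toluene, 80–110 °C
Reagents that add atoms: none
Why: The dirhodium carbenoid formed from 8 by loss of N2 adds to the electron-rich terminal siloxyvinyl bond of 6 (new C7–C8 bond and transient C6–C8 bond), placing the carbenoid vinyl group and the cyclopentenonyl group cis on cyclopropane 9. On heating, 9 undergoes a [3,3]-sigmatropic divinylcyclopropane (Cope) rearrangement through a boat transition state that breaks C6–C8 and forms C1–C10; the closest known reaction type is the tandem cyclopropanation–Cope (formal 4+3) annulation of vinyldiazoacetates with 2-siloxydienes. The seven-membered ring is closed by this pericyclic ring expansion of the three-membered ring, not by an end-to-end cyclisation, so both new ring alkenes (C5=C6 and C8=C9) are necessarily cis. The C1 stereocentre is controlled by the chiral prolinate ligands, which fix the cyclopropane carbons C6 and C8, and by the stereospecific boat geometry, which relays that configuration to C1. The step needs chemoselectivity for the silyl enol ether over the enone alkene, secured by the electrophilic donor/acceptor carbenoid and the hydrocarbon solvent (which also disfavours vinylogous attack), and it needs the cis-divinyl isomer, which the donor–acceptor substituted C6–C8 bond can reach by reversible opening should the trans isomer form. Because the C1 methyl group points into the boat, the rearrangement is driven thermally after the low-temperature cyclopropanation.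

Step 6
Reactants: 10 methyl (8aR)-4-[(tert-butyldimethylsilyl)oxy]-8a-methyl-3-oxo-1,2,3,5,8,8a-hexahydroazulene-6-carboxylate
Product: 12 methyl (3R,3aR,8aR)-3-hydroxy-8a-methyl-4-oxo-3-(propan-2-yl)-1,2,3,3a,4,5,8,8a-octahydroazulene-6-carboxylate, via tertiary-alcohol silyl enol ether 11 (not isolated)
Conditions: CeCl3 (anhydrous), i-PrMgCl, THF, −78 °C; then AcOH, n-Bu4NF, THF, −78 → 0 °C
Reagents that add atoms: isopropylmagnesium chloride, CC(C)[Mg]Cl
Why: Organocerium 1,2-addition to the weakly electrophilic, enolisable vinylogous silyl ester carbonyl spares the methyl enoate and should come from the α-face, away from the C1 methyl group, so that the C4 hydroxyl is β; buffered fluoride then cleaves the silyl enol ether without acid (no Stork–Danheiser loss of the tertiary hydroxyl) and C5 should settle with its hydrogen α, giving the trans-fused, hydrogen-bonded β-hydroxy ketone in which C6 is cis to the hydroxyl and not to the isopropyl group.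

Step 7
Reactants: 12 methyl (3R,3aR,8aR)-3-hydroxy-8a-methyl-4-oxo-3-(propan-2-yl)-1,2,3,3a,4,5,8,8a-octahydroazulene-6-carboxylate
Product: 13 methyl (3R,3aS,4S,8aR)-3,4-dihydroxy-8a-methyl-3-(propan-2-yl)-1,2,3,3a,4,5,8,8a-octahydroazulene-6-carboxylate
Conditions: Me4NBH(OAc)3, MeCN–AcOH (1:1), −30 → 0 °C
Reagents that add atoms: none
Why: Evans–Saksena reduction: the C4 hydroxyl exchanges onto boron and delivers hydride intramolecularly to the β-face of the C6 ketone, giving the 6α-alcohol, whereas external hydride on a boron chelate would attack the open α-face (anti to the C1 methyl) and give the C6 epimer.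

Step 8
Reactants: 13 methyl (3R,3aS,4S,8aR)-3,4-dihydroxy-8a-methyl-3-(propan-2-yl)-1,2,3,3a,4,5,8,8a-octahydroazulene-6-carboxylate
Product: 14 (3R,3aS,4S,8aR)-6-(hydroxymethyl)-8a-methyl-3-(propan-2-yl)-1,2,3,3a,4,5,8,8a-octahydroazulene-3,4-diol
Conditions: i-Bu2AlH (5 equiv), CH2Cl2, −78 → −20 °C; aqueous potassium sodium tartrate
Reagents that add atoms: none
Why: Aluminium hydride 1,2-reduction of the α,β-unsaturated methyl ester gives the primary allylic alcohol and leaves the C8=C9 alkene and both carbinol centres untouched.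

Step 9
Reactants: 14 (3R,3aS,4S,8aR)-6-(hydroxymethyl)-8a-methyl-3-(propan-2-yl)-1,2,3,3a,4,5,8,8a-octahydroazulene-3,4-diol
Product: 16 (3R,3aS,4S,8aR)-6,8a-dimethyl-3-(propan-2-yl)-1,2,3,3a,4,5,8,8a-octahydroazulene-3,4-diol, via allylic methanesulfonate 15 (not isolated)
Conditions: MeSO2Cl (1.05 equiv), Et3N, THF, −40 °C; then LiEt3BH, −40 → 0 °C
Reagents that add atoms: none
Why: Allylic deoxygenation by sulfonate reduction: the unhindered primary allylic hydroxyl is sulfonylated much faster than the hindered secondary and the tertiary hydroxyl, and LiEt3BH displaces the mesylate by SN2 hydride attack, leaving the C8 methyl group without moving the alkene.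

Step 10
Reactants: 16 (3R,3aS,4S,8aR)-6,8a-dimethyl-3-(propan-2-yl)-1,2,3,3a,4,5,8,8a-octahydroazulene-3,4-diol, 17 4-(benzyloxy)benzoic acid
Product: 18 (3R,3aS,4S,8aR)-3-hydroxy-6,8a-dimethyl-3-(propan-2-yl)-1,2,3,3a,4,5,8,8a-octahydroazulen-4-yl 4-(benzyloxy)benzoate
Conditions: DCC, DMAP, CH2Cl2, 0 → 23 °C
Reagents that add atoms: none
Why: Steglich esterification acylates only the secondary C6 hydroxyl, the tertiary C4 hydroxyl being inert to carbodiimide/DMAP activation, and the phenol is carried as its benzyl ether.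

Step 11
Reactants: 18 (3R,3aS,4S,8aR)-3-hydroxy-6,8a-dimethyl-3-(propan-2-yl)-1,2,3,3a,4,5,8,8a-octahydroazulen-4-yl 4-(benzyloxy)benzoate
Product: 19 8α,9α-epoxide of 18 (oxirane on C8–C9 on the face opposite the C1 methyl group)
Conditions: 3-ClC6H4CO3H, NaHCO3, CH2Cl2, 0 °C
Reagents that add atoms: 3-chloroperbenzoic acid, OOC(=O)c1cccc(Cl)c1
Why: Prilezhaev epoxidation of the only alkene should occur on the α-face, anti to the axial C1 methyl group that is homoallylic to C9 (the bias that gives 2α,3α-epoxides from 5α-steroid 2-enes), which sets the C9 oxygen α.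

Step 12
Reactants: 19 8α,9α-epoxide of 18
Product: 20 (3R,3aS,4S,6S,7S,8aR)-3,6,7-trihydroxy-6,8a-dimethyl-3-(propan-2-yl)decahydroazulen-4-yl 4-(benzyloxy)benzoate
Conditions: HClO4 (cat., aq), THF–H2O (3:1), 0 → 23 °C
Reagents that add atoms: water, O
Why: Acid-catalysed epoxide hydrolysis: water opens the protonated trisubstituted epoxide at the tertiary carbon C8 with inversion, from the β-face, giving the trans diol with 8β-OH and 9α-OH, and the α-ester at C6 cannot participate from the rear.

Step 13
Reactants: 20 (3R,3aS,4S,6S,7S,8aR)-3,6,7-trihydroxy-6,8a-dimethyl-3-(propan-2-yl)decahydroazulen-4-yl 4-(benzyloxy)benzoate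
Product: 21 (3R,3aS,4S,6S,7S,8aR)-3,6,7-trihydroxy-6,8a-dimethyl-3-(propan-2-yl)decahydroazulen-4-yl 4-hydroxybenzoate
Conditions: H2 (1 atm), Pd/C, EtOAc, 23 °C
Reagents that add atoms: none
Why: Hydrogenolysis of the benzyl aryl ether over palladium releases the phenol, and no alkene or other reducible group remains at this stage.

Compound list

1 | tributyl(1-ethoxyethenyl)stannane | CCCC[Sn](CCCC)(CCCC)C(=C)OCC | starting material
2 | acetyltributylstannane, 1-(tributylstannyl)ethan-1-one | CCCC[Sn](CCCC)(CCCC)C(C)=O | intermediate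
3 | lithium 1-(tributylstannyl)ethenolate | [Li+].[O-]C(=C)[Sn](CCCC)(CCCC)CCCC | intermediate (not isolated)
4 | tributyl{1-[(tert-butyldimethylsilyl)oxy]ethenyl}stannane | CCCC[Sn](CCCC)(CCCC)C(=C)O[Si](C)(C)C(C)(C)C | intermediate
5 | 2-bromo-3-methylcyclopent-2-en-1-one | CC1=C(Br)C(=O)CC1 | starting material
6 | 2-{1-[(tert-butyldimethylsilyl)oxy]ethenyl}-3-methylcyclopent-2-en-1-one | C=C(O[Si](C)(C)C(C)(C)C)C1=C(C)CCC1=O | intermediate (precursor of the key step)
7 | methyl but-3-enoate | C=CCC(=O)OC | starting material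
8 | methyl 2-diazobut-3-enoate | C=CC(=[N+]=[N-])C(=O)OC | intermediate
9 | methyl (1S,2R)-2-[(tert-butyldimethylsilyl)oxy]-1-ethenyl-2-(2-methyl-5-oxocyclopent-1-en-1-yl)cyclopropane-1-carboxylate (vinyl and cyclopentenonyl groups cis) | C=C[C@@]1(C(=O)OC)C[C@@]1(O[Si](C)(C)C(C)(C)C)C2=C(C)CCC2=O | intermediate (not isolated)
10 | methyl (8aR)-4-[(tert-butyldimethylsilyl)oxy]-8a-methyl-3-oxo-1,2,3,5,8,8a-hexahydroazulene-6-carboxylate (C4 ketone, C5=C6 silyl enol ether, ester on C8 of the C8=C9 alkene, quaternary C1) | O=C1CC[C@]2(C)CC=C(C(=O)OC)CC(O[Si](C)(C)C(C)(C)C)=C12 | intermediate (product of the key step)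
11 | methyl (3R,8aR)-4-[(tert-butyldimethylsilyl)oxy]-3-hydroxy-8a-methyl-3-(propan-2-yl)-1,2,3,5,8,8a-hexahydroazulene-6-carboxylate (4β-OH) | CC(C)[C@]1(O)CC[C@]2(C)CC=C(C(=O)OC)CC(O[Si](C)(C)C(C)(C)C)=C21 | intermediate (not isolated)
12 | methyl (3R,3aR,8aR)-3-hydroxy-8a-methyl-4-oxo-3-(propan-2-yl)-1,2,3,3a,4,5,8,8a-octahydroazulene-6-carboxylate (4β-OH, 5α-H, C6 ketone) | CC(C)[C@]1(O)CC[C@]2(C)CC=C(C(=O)OC)CC(=O)[C@H]21 | intermediate
13 | methyl (3R,3aS,4S,8aR)-3,4-dihydroxy-8a-methyl-3-(propan-2-yl)-1,2,3,3a,4,5,8,8a-octahydroazulene-6-carboxylate (4β-OH, 6α-OH) | CC(C)[C@]1(O)CC[C@]2(C)CC=C(C(=O)OC)C[C@H](O)[C@H]21 | intermediate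
14 | (3R,3aS,4S,8aR)-6-(hydroxymethyl)-8a-methyl-3-(propan-2-yl)-1,2,3,3a,4,5,8,8a-octahydroazulene-3,4-diol | CC(C)[C@]1(O)CC[C@]2(C)CC=C(CO)C[C@H](O)[C@H]21 | intermediate
15 | primary allylic methanesulfonate of 14 | CC(C)[C@]1(O)CC[C@]2(C)CC=C(COS(C)(=O)=O)C[C@H](O)[C@H]21 | intermediate (not isolated)
16 | (3R,3aS,4S,8aR)-6,8a-dimethyl-3-(propan-2-yl)-1,2,3,3a,4,5,8,8a-octahydroazulene-3,4-diol | CC(C)[C@]1(O)CC[C@]2(C)CC=C(C)C[C@H](O)[C@H]21 | intermediate
17 | 4-(benzyloxy)benzoic acid | OC(=O)c1ccc(OCc2ccccc2)cc1 | starting material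
18 | (3R,3aS,4S,8aR)-3-hydroxy-6,8a-dimethyl-3-(propan-2-yl)-1,2,3,3a,4,5,8,8a-octahydroazulen-4-yl 4-(benzyloxy)benzoate | CC(C)[C@]1(O)CC[C@]2(C)CC=C(C)C[C@H](OC(=O)c3ccc(OCc4ccccc4)cc3)[C@H]21 | intermediate
19 | 8α,9α-epoxide of 18 (4β-OH, 5α-H, 6α-aroyloxy, oxirane oxygen α on C8 and C9) | CC(C)[C@]1(O)CC[C@]2(C)C[C@@H]3O[C@]3(C)C[C@H](OC(=O)c4ccc(OCc5ccccc5)cc4)[C@H]21 | intermediate
20 | (3R,3aS,4S,6S,7S,8aR)-3,6,7-trihydroxy-6,8a-dimethyl-3-(propan-2-yl)decahydroazulen-4-yl 4-(benzyloxy)benzoate (8β-OH, 9α-OH) | CC(C)[C@]1(O)CC[C@]2(C)C[C@H](O)[C@@](C)(O)C[C@H](OC(=O)c3ccc(OCc4ccccc4)cc3)[C@H]21 | intermediate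
21 | (3R,3aS,4S,6S,7S,8aR)-3,6,7-trihydroxy-6,8a-dimethyl-3-(propan-2-yl)decahydroazulen-4-yl 4-hydroxybenzoate | CC(C)[C@]1(O)CC[C@]2(C)C[C@H](O)[C@@](C)(O)C[C@H](OC(=O)c3ccc(O)cc3)[C@H]21 | target

Total step count: 13.
Longest linear sequence: 12 steps (steps 1–3 and 5–13; step 4 is a one-step branch).

Steps most likely to fail

Step 5. What may go wrong: weak enantiofacial discrimination by the catalyst on a hindered 1,1-disubstituted silyl enol ether, or vinylogous attack of the unsubstituted vinylcarbenoid competing with cyclopropanation. Fallback (auxiliary control in place of catalyst control; it sets out from compound 6 and comes back at compound 14):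
- But-3-enoic acid is esterified with (S)-pantolactone (DCC, DMAP) to (3S)-4,4-dimethyl-2-oxooxolan-3-yl but-3-enoate F1.
- Diazo transfer as in step 4 gives the diazo ester F2.
- Rh2(O2CC7H15)4 in hexanes, then heating, should convert 6 and F2 via the auxiliary-bearing divinylcyclopropane F3 into the pantolactonyl ester of the hydroazulenone F4. The C1 epimers are now diastereomers, and the wanted one would be purified by chromatography or crystallisation.
- F4 is carried through the operations of step 6 (via the tertiary-alcohol silyl enol ether F5 to the hydroxy ketone F6) and of step 7 (diol F7).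
- The i-Bu2AlH reduction of step 8 removes the auxiliary and delivers 14.

Step 6. What may go wrong: poor facial selectivity in the addition to C4, or loss of the tertiary hydroxyl (elimination or retro-aldol cleavage) when the enol ether is unmasked. Fallback (oxygen delivered to C4 by a hydroxyl-directed epoxidation instead of carbon delivered to one ketone face; it sets out from compound 10 and comes back at compound 12):
- The same organocerium addition is worked up with dilute HCl, so that 11 collapses by Stork–Danheiser transposition to the 4-isopropyl-4-en-6-one F8, in which C4 is no longer stereogenic.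
- Luche reduction (NaBH4, CeCl3·7H2O, MeOH) from the α-face should give the 6β-allylic alcohol F9.
- VO(acac)2/t-BuOOH epoxidises the C4=C5 bond syn to that hydroxyl, giving the 4β,5β-epoxy alcohol F10.
- Dess–Martin oxidation gives the epoxy ketone F11.
- SmI2 (THF–MeOH, −78 °C) cleaves the C5–O bond α to the ketone, keeping the 4β-hydroxyl and giving 12 after protonation at C5.

Step 3. What may go wrong: slow transmetalation of the hindered 1-silyloxyvinylstannane, with protodestannylation or desilylation overtaking the coupling. Fallback (silyl enol ether made after the C5–C6 bond instead of before; it sets out from compounds 5 and 1 and comes back at compound 6):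
- Stille coupling of 5 with 1 gives 2-(1-ethoxyethenyl)-3-methylcyclopent-2-en-1-one F12.
- Brief aqueous acid gives 2-acetyl-3-methylcyclopent-2-en-1-one F13.
- Kinetic deprotonation (LiN(i-Pr)2, THF, −78 °C, inverse addition) to the lithium enolate F14, then t-BuMe2SiOSO2CF3, gives 6.
- The price is that the γ-hydrogens of F13 are activated by both carbonyl groups, so regioisomeric dienol ethers may have to be separated.

Further compounds

F1 | step 5 | (3S)-4,4-dimethyl-2-oxooxolan-3-yl but-3-enoate | C=CCC(=O)O[C@@H]1C(=O)OCC1(C)C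
F2 | step 5 | (3S)-4,4-dimethyl-2-oxooxolan-3-yl 2-diazobut-3-enoate | C=CC(=[N+]=[N-])C(=O)O[C@@H]1C(=O)OCC1(C)C
F3 | step 5 | (3S)-4,4-dimethyl-2-oxooxolan-3-yl ester analogue of cyclopropane 9 | C=C[C@@]1(C(=O)O[C@@H]3C(=O)OCC3(C)C)C[C@@]1(O[Si](C)(C)C(C)(C)C)C2=C(C)CCC2=O
F4 | step 5 | (3S)-4,4-dimethyl-2-oxooxolan-3-yl ester analogue of 10 | O=C1CC[C@]2(C)CC=C(C(=O)O[C@@H]3C(=O)OCC3(C)C)CC(O[Si](C)(C)C(C)(C)C)=C12
F5 | step 5 | (3S)-4,4-dimethyl-2-oxooxolan-3-yl ester analogue of 11 | CC(C)[C@]1(O)CC[C@]2(C)CC=C(C(=O)O[C@@H]3C(=O)OCC3(C)C)CC(O[Si](C)(C)C(C)(C)C)=C21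
F6 | step 5 | (3S)-4,4-dimethyl-2-oxooxolan-3-yl ester analogue of 12 | CC(C)[C@]1(O)CC[C@]2(C)CC=C(C(=O)O[C@@H]3C(=O)OCC3(C)C)CC(=O)[C@H]21
F7 | step 5 | (3S)-4,4-dimethyl-2-oxooxolan-3-yl ester analogue of 13 | CC(C)[C@]1(O)CC[C@]2(C)CC=C(C(=O)O[C@@H]3C(=O)OCC3(C)C)C[C@H](O)[C@H]21
F8 | step 6 | methyl (8aR)-8a-methyl-4-oxo-3-(propan-2-yl)-1,2,4,5,8,8a-hexahydroazulene-6-carboxylate | CC(C)C1=C2C(=O)CC(C(=O)OC)=CC[C@@]2(C)CC1
F9 | step 6 | methyl (4R,8aR)-4-hydroxy-8a-methyl-3-(propan-2-yl)-1,2,4,5,8,8a-hexahydroazulene-6-carboxylate (6β-OH) | CC(C)C1=C2[C@H](O)CC(C(=O)OC)=CC[C@@]2(C)CC1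
F10 | step 6 | 4β,5β-epoxide of F9 (6β-OH) | CC(C)[C@]12CC[C@]3(C)CC=C(C(=O)OC)C[C@@H](O)[C@]13O2
F11 | step 6 | 4β,5β-epoxy-6-ketone from F10 | CC(C)[C@]12CC[C@]3(C)CC=C(C(=O)OC)CC(=O)[C@]13O2
F12 | step 3 | 2-(1-ethoxyethenyl)-3-methylcyclopent-2-en-1-one | C=C(OCC)C1=C(C)CCC1=O
F13 | step 3 | 2-acetyl-3-methylcyclopent-2-en-1-one | CC(=O)C1=C(C)CCC1=O
F14 | step 3 | lithium 1-(2-methyl-5-oxocyclopent-1-en-1-yl)ethenolate | [Li+].[O-]C(=C)C1=C(C)CCC1=O
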